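**Retrosynthetic overview**

1. The C6–CH2 bond is made last but one, by Negishi sp3–sp2 coupling of a (cyclohexyl)methylzinc iodide with 6-iodo-tetra-O-benzylluteolin. Rings A, C and B of the flavone are taken intact from luteolin (selective benzylation, C6 iodination).
2. The cyclohexane is the only ring built. It comes from a formal (4+2) annulation: 3-methylbut-2-enal supplies the ring CH and the CMe2 carbon, and the 4-oxopentyl radical from 5-oxohexanoic acid supplies the three ring CH2 groups and the carbinol carbon. Radical conjugate addition and enamine aldol closure run under one chiral amine and set both stereocentres.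
3. Enabling feature: in the cyclohexane ring both the carbinol carbon C(OH)CH3 and the quaternary CMe2 carbon are β to the exocyclic benzylic carbon, through the ring CH. With the benzylic carbon raised to the aldehyde level, the ring is an aldol adduct (ring CH to carbinol carbon) of a conjugate adduct (ring CH2 to CMe2).
4. After the key step the aldehyde carbon is taken down to CH2I and becomes the benzylic CH2 of the target. Ring order: cyclohexane (step 1), then union with the preformed flavone rings and debenzylation.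

Key step: step 1

Remark on stereochemistry: the target is read as the trans isomer (tertiary hydroxyl trans to the arylmethyl group on the cyclohexane), (1S,6S) in cyclohexylmethyl numbering. The facial sense of the amine catalyst is assumed to follow the usual steric model for diarylprolinol silyl ethers (attack anti to the diarylmethyl group).

**Route**

Step 1
Reactants: 1 3-methylbut-2-enal, 2 5-oxohexanoic acid
Product: 3 (1S,2S)-2-hydroxy-2,6,6-trimethylcyclohexane-1-carbaldehyde
Conditions: 1 (excess), (R)-2-{bis[3,5-bis(trifluoromethyl)phenyl](trimethylsilyloxy)methyl}pyrrolidine (20 mol%), 2,4,5,6-tetrakis(carbazol-9-yl)isophthalonitrile (4CzIPN, 2 mol%), MeCN, blue LEDs (456 nm), 20 °C, argon; crude product used directly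
Reagents that add atoms: none
Why: Proposed new method: condensation of 1 with the amine gives an iminium ion whose counter-ion is the carboxylate of 2; excited 4CzIPN oxidises this carboxylate, CO2 is lost, the 4-oxopentyl radical adds to the iminium β-carbon (first new bond, to the carbon that becomes the ring CMe2), and the reduced photocatalyst converts the α-iminyl radical cation into the (E)-enamine. The enamine carbon then attacks the tethered methyl ketone in a 6-(enolexo)-exo-trig aldol closure (second new bond, ring closed), and hydrolysis releases 3 and the amine. The closest known reaction types are the photoredox radical conjugate addition to enal-derived iminium ions, its cascade variant in which a ketone-bearing radical from a cyclopropanol is trapped and the enamine closes a cyclopentanol by aldol addition, and the amine-catalysed 6-enolexo aldolisation of 1,7-dicarbonyl compounds; new here are the quaternary carbon made by radical addition to a β,β-disubstituted enal and the six-membered closure onto a ketone in the same cascade. The configuration of the ring CH should be set by the (R)-diaryl(silyloxy)methyl group, which shields one face of the s-trans (E)-enamine so that the ketone adds to the open face; the configuration of the carbinol carbon should follow from the compact transition state in which the developing alkoxide stays next to the iminium nitrogen, the ring tether sits equatorial and the ketone methyl axial, which places OH trans to the formyl group. The step needs 1,4- over 1,2-addition of the radical and an aldol closure faster than loss of the enamine: the cationic iminium directs the nucleophilic alkyl radical to its β-carbon, and the gem-dimethyl group preorganises the chain for ring closure.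

Step 2
Reactants: 3 (1S,2S)-2-hydroxy-2,6,6-trimethylcyclohexane-1-carbaldehyde
Product: 4 (1S,2R)-2-(hydroxymethyl)-1,3,3-trimethylcyclohexan-1-ol
Conditions: NaBH4, MeOH, 0 °C
Reagents that add atoms: none
Why: Borohydride reduction of the aldehyde is fast at 0 °C and removes the epimerisable, retro-aldol-prone β-hydroxy aldehyde without touching either stereocentre (the descriptor at the ring CH changes only through priority rules).

Step 3
Reactants: 4 (1S,2R)-2-(hydroxymethyl)-1,3,3-trimethylcyclohexan-1-ol
Product: 5 (1S,2S)-2-(iodomethyl)-1,3,3-trimethylcyclohexan-1-ol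
Conditions: PPh3, iodine, imidazole, toluene, 25 to 60 °C
Reagents that add atoms: iodine, [I][I]
Why: Appel iodination activates only the primary hydroxyl as its alkoxyphosphonium ion, which iodide displaces in an SN2 step, while the hindered tertiary hydroxyl cannot be displaced.

Step 4
Reactants: 5 (1S,2S)-2-(iodomethyl)-1,3,3-trimethylcyclohexan-1-ol
Product: 6 {[(1S,2S)-2-(iodomethyl)-1,3,3-trimethylcyclohexyl]oxy}trimethylsilane
Conditions: 1-(trimethylsilyl)imidazole, CH2Cl2, 25 °C
Reagents that add atoms: 1-(trimethylsilyl)imidazole, C[Si](C)(C)n1ccnc1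
Why: The N-silylimidazole silylates the hindered tertiary alcohol under neutral conditions, so that the later organozinc is not protonated intramolecularly; the primary iodide is inert.

Step 5
Reactants: 7 luteolin
Product: 8 7-(benzyloxy)-2-[3,4-bis(benzyloxy)phenyl]-5-hydroxy-4H-chromen-4-one
Conditions: BnBr (3.1 equiv), K2CO3, DMF, 25 °C
Reagents that add atoms: benzyl bromide, BrCc1ccccc1
Why: Williamson benzylation alkylates the three acidic phenols (O7, O3', O4') and should leave the 5-hydroxyl, which is hydrogen-bonded to the C4 carbonyl and much less nucleophilic.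

Step 6
Reactants: 8 7-(benzyloxy)-2-[3,4-bis(benzyloxy)phenyl]-5-hydroxy-4H-chromen-4-one
Product: 9 7-(benzyloxy)-2-[3,4-bis(benzyloxy)phenyl]-5-hydroxy-6-iodo-4H-chromen-4-one
Conditions: benzyltrimethylammonium dichloroiodate, CaCO3, CH2Cl2–MeOH, 25 °C
Reagents that add atoms: benzyltrimethylammonium dichloroiodate, C[N+](C)(C)Cc1ccccc1.Cl[I-]Cl
Why: Electrophilic aromatic iodination with this mild iodonium source should occur on the most electron-rich ring A at C6, ortho to the free chelated 5-hydroxyl, the regiochemistry established for 5-hydroxy-7-alkoxyflavones; CaCO3 buffers the HCl released.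

Step 7
Reactants: 9 7-(benzyloxy)-2-[3,4-bis(benzyloxy)phenyl]-5-hydroxy-6-iodo-4H-chromen-4-one
Product: 10 5,7-bis(benzyloxy)-2-[3,4-bis(benzyloxy)phenyl]-6-iodo-4H-chromen-4-one
Conditions: BnBr, K2CO3, DMF, 70 °C
Reagents that add atoms: benzyl bromide, BrCc1ccccc1
Why: Under more forcing Williamson conditions the chelated 5-hydroxyl is benzylated as well, which removes the last acidic proton before the organozinc coupling.

Step 8
Reactants: 6 {[(1S,2S)-2-(iodomethyl)-1,3,3-trimethylcyclohexyl]oxy}trimethylsilane, 10 5,7-bis(benzyloxy)-2-[3,4-bis(benzyloxy)phenyl]-6-iodo-4H-chromen-4-one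
Product: 13 5,7-bis(benzyloxy)-2-[3,4-bis(benzyloxy)phenyl]-6-{[(1S,6S)-6-hydroxy-2,2,6-trimethylcyclohexyl]methyl}-4H-chromen-4-one, via alkylzinc iodide 11 (not isolated), via silyl-protected coupling product 12 (not isolated)
Conditions: 6, Zn dust, LiCl, THF, 45 °C; then 10, Pd(OAc)2 (5 mol%), SPhos (10 mol%), THF, 55 °C; then 10% aq. citric acid, MeOH, 25 °C
Reagents that add atoms: none
Why: LiCl-assisted zinc insertion into the primary C–I bond gives an alkylzinc iodide that tolerates the silyl ether, the chromenone carbonyl and the benzyl ethers; in the Negishi coupling the bulky biarylphosphine should promote oxidative addition of the di-ortho-substituted aryl iodide and reductive elimination over β-hydride elimination without involving either stereocentre, and the mild acid then cleaves the trimethylsilyl ether.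

Step 9
Reactants: 13 5,7-bis(benzyloxy)-2-[3,4-bis(benzyloxy)phenyl]-6-{[(1S,6S)-6-hydroxy-2,2,6-trimethylcyclohexyl]methyl}-4H-chromen-4-one
Product: 14 2-(3,4-dihydroxyphenyl)-5,7-dihydroxy-6-{[(1S,6S)-6-hydroxy-2,2,6-trimethylcyclohexyl]methyl}-4H-chromen-4-one
Conditions: H2 (1 atm), Pd/C (10%), EtOAc–MeOH, 25 °C
Reagents that add atoms: none
Why: Catalytic hydrogenolysis cleaves the four aryl benzyl ethers under conditions at which the tertiary alcohol, the aryl–CH2 bond and the chromenone C2–C3 double bond should persist.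

**Compound list**

1 | 3-methylbut-2-enal | CC(C)=CC=O | starting material
2 | 5-oxohexanoic acid | CC(=O)CCCC(=O)O | starting material
3 | (1S,2S)-2-hydroxy-2,6,6-trimethylcyclohexane-1-carbaldehyde | CC1(C)CCC[C@](C)(O)[C@H]1C=O | intermediate
4 | (1S,2R)-2-(hydroxymethyl)-1,3,3-trimethylcyclohexan-1-ol | CC1(C)CCC[C@](C)(O)[C@H]1CO | intermediate
5 | (1S,2S)-2-(iodomethyl)-1,3,3-trimethylcyclohexan-1-ol | CC1(C)CCC[C@](C)(O)[C@H]1CI | intermediate
6 | {[(1S,2S)-2-(iodomethyl)-1,3,3-trimethylcyclohexyl]oxy}trimethylsilane | CC1(C)CCC[C@](C)(O[Si](C)(C)C)[C@H]1CI | intermediate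
7 | luteolin, 2-(3,4-dihydroxyphenyl)-5,7-dihydroxy-4H-chromen-4-one | O=c1cc(-c2ccc(O)c(O)c2)oc2cc(O)cc(O)c12 | starting material
8 | 7-(benzyloxy)-2-[3,4-bis(benzyloxy)phenyl]-5-hydroxy-4H-chromen-4-one | O=c1cc(-c2ccc(OCc3ccccc3)c(OCc3ccccc3)c2)oc2cc(OCc3ccccc3)cc(O)c12 | intermediate
9 | 7-(benzyloxy)-2-[3,4-bis(benzyloxy)phenyl]-5-hydroxy-6-iodo-4H-chromen-4-one | O=c1cc(-c2ccc(OCc3ccccc3)c(OCc3ccccc3)c2)oc2cc(OCc3ccccc3)c(I)c(O)c12 | intermediate
10 | 5,7-bis(benzyloxy)-2-[3,4-bis(benzyloxy)phenyl]-6-iodo-4H-chromen-4-one | O=c1cc(-c2ccc(OCc3ccccc3)c(OCc3ccccc3)c2)oc2cc(OCc3ccccc3)c(I)c(OCc3ccccc3)c12 | intermediate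
11 | iodo{[(1S,6S)-2,2,6-trimethyl-6-(trimethylsilyloxy)cyclohexyl]methyl}zinc | CC1(C)CCC[C@](C)(O[Si](C)(C)C)[C@H]1C[Zn]I | intermediate
12 | 5,7-bis(benzyloxy)-2-[3,4-bis(benzyloxy)phenyl]-6-{[(1S,6S)-2,2,6-trimethyl-6-(trimethylsilyloxy)cyclohexyl]methyl}-4H-chromen-4-one | CC1(C)CCC[C@](C)(O[Si](C)(C)C)[C@H]1Cc1c(OCc2ccccc2)cc2oc(-c3ccc(OCc4ccccc4)c(OCc4ccccc4)c3)cc(=O)c2c1OCc1ccccc1 | intermediate
13 | 5,7-bis(benzyloxy)-2-[3,4-bis(benzyloxy)phenyl]-6-{[(1S,6S)-6-hydroxy-2,2,6-trimethylcyclohexyl]methyl}-4H-chromen-4-one | CC1(C)CCC[C@](C)(O)[C@H]1Cc1c(OCc2ccccc2)cc2oc(-c3ccc(OCc4ccccc4)c(OCc4ccccc4)c3)cc(=O)c2c1OCc1ccccc1 | intermediate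
14 | 2-(3,4-dihydroxyphenyl)-5,7-dihydroxy-6-{[(1S,6S)-6-hydroxy-2,2,6-trimethylcyclohexyl]methyl}-4H-chromen-4-one | CC1(C)CCC[C@](C)(O)[C@H]1Cc1c(O)cc2oc(-c3ccc(O)c(O)c3)cc(=O)c2c1O | target

**Step count and risks**

Total steps: 9. Longest linear sequence: 6 steps (steps 1, 2, 3, 4, 8, 9).

Steps most likely to fail:

Step 1. The enal may self-condense through its dienamine under amine catalysis. The 4-oxopentyl radical may be reduced or quenched by hydrogen-atom transfer before it reaches the hindered iminium β-carbon. The aldol closure may proceed with insufficient diastereo- or enantiocontrol. The fallback uses known polar chemistry, sets out from 1 and comes back at 3. The Grignard reagent [3-(2-methyl-1,3-dioxolan-2-yl)propyl]magnesium chloride F1, made from commercial 2-(3-chloropropyl)-2-methyl-1,3-dioxolane and Mg in THF, is added to 1 with catalytic CuBr·SMe2 and TMSCl at −78 °C. This should give the conjugate adduct as (E)-{[3,3-dimethyl-6-(2-methyl-1,3-dioxolan-2-yl)hex-1-en-1-yl]oxy}trimethylsilane F2. Aqueous HCl in THF hydrolyses the silyl enol ether and the dioxolane to the achiral ketoaldehyde 3,3-dimethyl-7-oxooctanal F3. (S)-Proline in DMSO at 20 °C should then effect the 6-enolexo aldolisation to 3, with the carboxylic acid directing the ketone to the same enamine face as in the main route.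

Step 8. Transmetalation and reductive elimination between the β-branched, heavily substituted alkylzinc and an aryl iodide flanked by two benzyloxy groups may be slow, so that protodezincation and hydrodeiodination take over. The fallback reverses the polarity, sets out from 3 and 10 and comes back at 14. Aldehyde 3 is silylated with 1-(trimethylsilyl)imidazole to (1S,2S)-2,6,6-trimethyl-2-[(trimethylsilyl)oxy]cyclohexane-1-carbaldehyde F4. Iodide 10 is converted by iodine–magnesium exchange (iPrMgCl·LiCl, THF, −40 °C) into {5,7-bis(benzyloxy)-2-[3,4-bis(benzyloxy)phenyl]-4-oxo-4H-chromen-6-yl}magnesium chloride F5. Addition of F5 to F4 should give, as a mixture of carbinol epimers, 5,7-bis(benzyloxy)-2-[3,4-bis(benzyloxy)phenyl]-6-{hydroxy[(1R,6S)-2,2,6-trimethyl-6-(trimethylsilyloxy)cyclohexyl]methyl}-4H-chromen-4-one F6. Hydrogenolysis (H2, Pd(OH)2/C, EtOAc–MeOH, trace HCl) should remove the four benzyl groups, the silyl group and the benzylic hydroxyl, the last through the ortho-quinone methide once the flanking phenols are free, to give 14.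

Step 9. The pyranone C2–C3 double bond may be partly saturated, or cleavage of the hindered 5-O-benzyl ether may stall. The fallback replaces the reductive global deprotection by an acidolytic one, sets out from 7 (using zinc reagent 11) and comes back at 14. Luteolin 7 is converted with MOMCl and iPr2NEt into 2-[3,4-bis(methoxymethoxy)phenyl]-5-hydroxy-7-(methoxymethoxy)-4H-chromen-4-one F7. Iodination at C6 as in step 6 should give 2-[3,4-bis(methoxymethoxy)phenyl]-5-hydroxy-6-iodo-7-(methoxymethoxy)-4H-chromen-4-one F8. Capping of O5 (NaH, MOMCl) gives 2-[3,4-bis(methoxymethoxy)phenyl]-6-iodo-5,7-bis(methoxymethoxy)-4H-chromen-4-one F9. Negishi coupling with 11 under the conditions of step 8 should give 2-[3,4-bis(methoxymethoxy)phenyl]-5,7-bis(methoxymethoxy)-6-{[(1S,6S)-2,2,6-trimethyl-6-(trimethylsilyloxy)cyclohexyl]methyl}-4H-chromen-4-one F10. Dilute HCl in MeOH at 20 °C removes the four acetal groups and the silyl group to give 14.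

**Further compounds**

F1 | step 1 | [3-(2-methyl-1,3-dioxolan-2-yl)propyl]magnesium chloride | CC1(CCC[Mg]Cl)OCCO1
F2 | step 1 | (E)-{[3,3-dimethyl-6-(2-methyl-1,3-dioxolan-2-yl)hex-1-en-1-yl]oxy}trimethylsilane | C[Si](C)(C)O/C=C/C(C)(C)CCCC1(C)OCCO1
F3 | step 1 | 3,3-dimethyl-7-oxooctanal | CC(=O)CCCC(C)(C)CC=O
F4 | step 8 | (1S,2S)-2,6,6-trimethyl-2-[(trimethylsilyl)oxy]cyclohexane-1-carbaldehyde | CC1(C)CCC[C@](C)(O[Si](C)(C)C)[C@H]1C=O
F5 | step 8 | {5,7-bis(benzyloxy)-2-[3,4-bis(benzyloxy)phenyl]-4-oxo-4H-chromen-6-yl}magnesium chloride | O=c1cc(-c2ccc(OCc3ccccc3)c(OCc3ccccc3)c2)oc2cc(OCc3ccccc3)c([Mg]Cl)c(OCc3ccccc3)c12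
F6 | step 8 | 5,7-bis(benzyloxy)-2-[3,4-bis(benzyloxy)phenyl]-6-{hydroxy[(1R,6S)-2,2,6-trimethyl-6-(trimethylsilyloxy)cyclohexyl]methyl}-4H-chromen-4-one | CC1(C)CCC[C@](C)(O[Si](C)(C)C)[C@H]1C(O)c1c(OCc2ccccc2)cc2oc(-c3ccc(OCc4ccccc4)c(OCc4ccccc4)c3)cc(=O)c2c1OCc1ccccc1
F7 | step 9 | 2-[3,4-bis(methoxymethoxy)phenyl]-5-hydroxy-7-(methoxymethoxy)-4H-chromen-4-one | O=c1cc(-c2ccc(OCOC)c(OCOC)c2)oc2cc(OCOC)cc(O)c12
F8 | step 9 | 2-[3,4-bis(methoxymethoxy)phenyl]-5-hydroxy-6-iodo-7-(methoxymethoxy)-4H-chromen-4-one | O=c1cc(-c2ccc(OCOC)c(OCOC)c2)oc2cc(OCOC)c(I)c(O)c12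
F9 | step 9 | 2-[3,4-bis(methoxymethoxy)phenyl]-6-iodo-5,7-bis(methoxymethoxy)-4H-chromen-4-one | O=c1cc(-c2ccc(OCOC)c(OCOC)c2)oc2cc(OCOC)c(I)c(OCOC)c12
F10 | step 9 | 2-[3,4-bis(methoxymethoxy)phenyl]-5,7-bis(methoxymethoxy)-6-{[(1S,6S)-2,2,6-trimethyl-6-(trimethylsilyloxy)cyclohexyl]methyl}-4H-chromen-4-one | CC1(C)CCC[C@](C)(O[Si](C)(C)C)[C@H]1Cc1c(OCOC)cc2oc(-c3ccc(OCOC)c(OCOC)c3)cc(=O)c2c1OCOC
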